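**Retrosynthetic overview**

- The strategy rests on ring B (C5–C6–C7–C8–C9–C10, labdane numbering): it holds the only C=C of the target, the trisubstituted C7=C8 bearing the C17 acetoxymethyl group. Ring-closing metathesis opens it to a C5 allyl arm and a C8 methylidene on an intact ring A. Ring A is made first, ring B last.
- A C1 ketone on ring A, absent from the target, is carried as a relay. It directs the conjugate reduction (C5), the C10 methylation and the ketal Claisen rearrangement that forms C10–C9, and is removed at the end through its tosylhydrazone.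
- C10–C9 (with both stereocentres) comes from the ring A enol ether of a (Z)-allylic alcohol. This alcohol is made from methyl (R)-citronellate (source of C13) by ozonolysis and a Z-selective Wittig reaction; the C17 oxygen is added afterwards by allylic oxidation.
- Ring A: 4,4-dimethylcyclohexane-1,3-dione, vinylogous ester, allyl Grignard addition and hydrolysis, enantioselective copper hydride reduction with in-flask methylation.

Key step: step 12

Assumption: labdane numbering is used for all intermediates (the target is in the ent-labdane series, 5R,9S,10R,13R); methyl (R)-citronellate and 1-[(tert-butyldimethylsilyl)oxy]propan-2-one are taken as purchasable.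

**Route**

Step 1
Reactants: 1 4,4-dimethylcyclohexane-1,3-dione
Product: 2 3-ethoxy-6,6-dimethylcyclohex-2-en-1-one
Conditions: EtOH, TsOH·H2O (cat.), toluene, reflux, Dean–Stark
Reagents that add atoms: ethanol, CCO
Why: Acid-catalysed vinylogous ester formation with azeotropic water removal; ethanol should engage the unhindered carbonyl, leaving free the ketone next to the gem-dimethyl carbon, and the minor regioisomer is removed by chromatography.

Step 2
Reactants: 2 3-ethoxy-6,6-dimethylcyclohex-2-en-1-one; 3 allylmagnesium bromide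
Product: 5 4,4-dimethyl-3-(prop-2-en-1-yl)cyclohex-2-en-1-one, via tertiary allylic alcohol 4 (not isolated)
Conditions: 3 (1.5 equiv), THF, 0 °C; then 1 M HCl, 0 °C, short contact
Reagents that add atoms: water, O
Why: Stork–Danheiser sequence: the allyl Grignard reagent adds 1,2 even to the neopentyl-flanked vinylogous ester carbonyl through a cyclic six-centre transfer, and cold dilute acid ionises the tertiary allylic alcohol and hydrolyses the enol ether to the transposed enone; the brief acid contact should keep the allyl alkene out of conjugation.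

Step 3
Reactants: 5 4,4-dimethyl-3-(prop-2-en-1-yl)cyclohex-2-en-1-one
Product: 7 (2S,3S)-2,4,4-trimethyl-3-(prop-2-en-1-yl)cyclohexan-1-one, via silyl enol ether 6 (not isolated)
Conditions: CuCl (5 mol%), NaOtBu (5 mol%), (R)-p-tol-BINAP (5 mol%; ligand hand confirmed on the first run, antipode used if the sense is opposite), Ph2SiH2 (1.0 equiv), toluene, 0 °C to rt; then Bu4N[Ph3SiF2] (1.1 equiv), MeI (3 equiv), CH2Cl2, rt
Reagents that add atoms: iodomethane, CI
Why: Copper hydride asymmetric conjugate reduction followed by fluoride-triggered enolate alkylation: the bisphosphine-ligated monovalent copper hydride delivers hydride to one enantiotopic face of the β-carbon and sets labdane C5 (3S in the ketone). The regiodefined silyl enol ether is opened by the difluorosilicate and methylated only at C2, trans to the neighbouring allyl group; C2 is planarised again in step 9, so its configuration is of no consequence, and the terminal alkene is inert to the catalyst at this temperature.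

Step 4
Reactants: 7 (2S,3S)-2,4,4-trimethyl-3-(prop-2-en-1-yl)cyclohexan-1-one
Product: 8 (2S,3S)-1,1-dimethoxy-2,4,4-trimethyl-3-(prop-2-en-1-yl)cyclohexane
Conditions: HC(OMe)3 (3 equiv), MeOH, TsOH·H2O (cat.), rt; Et3N quench
Reagents that add atoms: methanol, CO; trimethyl orthoformate, COC(OC)OC
Why: Acid-catalysed ketalisation with the orthoformate as dehydrating agent gives the activated form of the C1 carbonyl needed for alcohol exchange; the C3 stereocentre is not adjacent to the reacting carbon and cannot epimerise.

Step 5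
Reactants: 9 methyl (3R)-3,7-dimethyloct-6-enoate (methyl (R)-citronellate)
Product: 11 methyl (3R)-6-hydroxy-3-methylhexanoate, via aldehyde 10 (not isolated)
Conditions: O3, CH2Cl2/MeOH, −78 °C; then NaBH4 (3 equiv), −78 to 0 °C
Reagents that add atoms: ozone, [O-][O+]=O
Why: Ozonolysis of the trisubstituted alkene with reductive borohydride work-up; NaBH4 at or below 0 °C reduces the aldehyde and the peroxidic intermediates but not the methyl ester, and C3 (labdane C13) is untouched.

Step 6
Reactants: 11 methyl (3R)-6-hydroxy-3-methylhexanoate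
Product: 12 methyl (3R)-6-iodo-3-methylhexanoate
Conditions: I2, PPh3, imidazole, CH2Cl2, 0 °C to rt
Reagents that add atoms: iodine, II
Why: Appel-type iodination of a primary alcohol (SN2 on the alkoxyphosphonium ion), which the ester tolerates.

Step 7
Reactants: 12 methyl (3R)-6-iodo-3-methylhexanoate
Product: 13 [(4R)-6-methoxy-4-methyl-6-oxohexyl]triphenylphosphonium iodide
Conditions: PPh3 (1.2 equiv), MeCN, 80 °C
Reagents that add atoms: triphenylphosphine, c1ccc(cc1)P(c1ccccc1)c1ccccc1
Why: SN2 quaternisation of triphenylphosphine by a primary iodide.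

Step 8
Reactants: 13 [(4R)-6-methoxy-4-methyl-6-oxohexyl]triphenylphosphonium iodide; 14 1-[(tert-butyldimethylsilyl)oxy]propan-2-one
Product: 17 methyl (3R,6Z)-8-hydroxy-3,7-dimethyloct-6-enoate, via phosphonium ylide 15 (not isolated), via allylic silyl ether 16 (not isolated)
Conditions: KN(SiMe3)2 (1.0 equiv), THF, −78 °C; 14, −78 °C to rt; then 1 M HCl, MeOH, rt
Reagents that add atoms: none
Why: Wittig olefination of an α-silyloxy methyl ketone with an unstabilised ylide under salt-poor conditions, a combination known to favour the Z trisubstituted allylic ether (CH2O cis to the chain). The phosphonium C–H is far more acidic than the ester α-C–H, the ylide is consumed at low temperature before it can acylate on the ester, acidic methanol removes the silyl group in the same flask, and any E isomer is separated at the alcohol stage.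

Step 9
Reactants: 8 (2S,3S)-1,1-dimethoxy-2,4,4-trimethyl-3-(prop-2-en-1-yl)cyclohexane; 17 methyl (3R,6Z)-8-hydroxy-3,7-dimethyloct-6-enoate
Product: 20 methyl (3R,6R)-3,7-dimethyl-6-[(1S,6R)-1,5,5-trimethyl-2-oxo-6-(prop-2-en-1-yl)cyclohexyl]oct-7-enoate, via mixed ketal 18 (not isolated), via allyl enol ether 19 (not isolated)
Conditions: 8 (1.5 equiv), 17 (1.0 equiv), 2,4-dinitrophenol (5 mol%), xylene, 140 °C, MeOH distilled off
Reagents that add atoms: none
Why: Ketal Claisen rearrangement: acid-catalysed exchange of one methoxy group for alcohol 17 and loss of methanol give the allyl enol ethers, which equilibrate under the acid toward the tetrasubstituted C1=C10 isomer, and this undergoes the [3,3] shift through a chair transition state. The new C10–C9 bond forms on the ring face opposite the pseudoaxial C5 allyl group, which fixes C10 with its methyl cis to the allyl arm. The Z geometry of C8=C9 places the side chain so that the chair delivers the required C9 configuration; the E alcohol would give the C9 epimer.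

Step 10
Reactants: 20 methyl (3R,6R)-3,7-dimethyl-6-[(1S,6R)-1,5,5-trimethyl-2-oxo-6-(prop-2-en-1-yl)cyclohexyl]oct-7-enoate
Product: 21 methyl (3R,6R)-7-(hydroxymethyl)-3-methyl-6-[(1R,6R)-1,5,5-trimethyl-2-oxo-6-(prop-2-en-1-yl)cyclohexyl]oct-7-enoate
Conditions: SeO2 (0.5 equiv), t-BuOOH (3 equiv), salicylic acid (10 mol%), CH2Cl2, rt, stopped before full conversion
Reagents that add atoms: selenium dioxide, O=[Se]=O; tert-butyl hydroperoxide, CC(C)(C)OO
Why: Selenium dioxide allylic oxidation (ene reaction, then [2,3] shift) with the hydroperoxide as terminal oxidant; the 1,1-disubstituted isopropenyl alkene is far more reactive than the monosubstituted allyl alkene, and hydrogen is taken from the methyl group rather than from the hindered tertiary C9–H, so the double bond stays at C8 as a methylidene and no stereocentre is formed or disturbed.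

Step 11
Reactants: 21 methyl (3R,6R)-7-(hydroxymethyl)-3-methyl-6-[(1R,6R)-1,5,5-trimethyl-2-oxo-6-(prop-2-en-1-yl)cyclohexyl]oct-7-enoate
Product: 22 methyl (3R,6R)-7-[(acetyloxy)methyl]-3-methyl-6-[(1R,6R)-1,5,5-trimethyl-2-oxo-6-(prop-2-en-1-yl)cyclohexyl]oct-7-enoate
Conditions: Ac2O, pyridine, DMAP (cat.), CH2Cl2, 0 °C to rt
Reagents that add atoms: acetic anhydride, CC(=O)OC(C)=O
Why: DMAP-catalysed acetylation of a primary allylic alcohol; nothing else in the molecule is acylated.

Step 12
Reactants: 22 methyl (3R,6R)-7-[(acetyloxy)methyl]-3-methyl-6-[(1R,6R)-1,5,5-trimethyl-2-oxo-6-(prop-2-en-1-yl)cyclohexyl]oct-7-enoate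
Product: 23 methyl (3R)-5-[(1R,4aR,8aR)-2-[(acetyloxy)methyl]-5,5,8a-trimethyl-8-oxo-1,4,4a,5,6,7,8,8a-octahydronaphthalen-1-yl]-3-methylpentanoate
Conditions: second-generation Hoveyda–Grubbs catalyst (5 mol%), toluene (0.005 M), 80 °C, argon sparge
Reagents that add atoms: none
Why: Alkene metathesis: the ruthenium alkylidene exchanges first with the unhindered monosubstituted alkene of the C5 allyl arm to give a new alkylidene at C7, which adds intramolecularly [2+2] to the C8 methylidene; cycloreversion of the ruthenacyclobutane forms C7=C8 and returns Ru=CH2, and ethene leaves the hot sparged solution. The closest known reaction type is ring-closing metathesis of a monosubstituted/1,1-disubstituted 1,7-diene to a trisubstituted cyclohexene. Ring B closes as a six-membered carbocycle by this alkylidene transfer between two arms that are trans on ring A and both equatorial in the chair with C20 axial, so only the trans-fused bicycle can form. No stereocentre is created; C5, C9, C10 and C13 pass through unchanged. The step needs ring closure to outrun intermolecular cross-metathesis and alkene isomerisation: the substrate has only these two alkenes, six-ring closure is entropically favoured, the solution is dilute, and the catalyst does not initiate on the hindered 1,1-disubstituted alkene; the C1 ketone, methyl ester and allylic acetate are spectators.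

Step 13
Reactants: 23 methyl (3R)-5-[(1R,4aR,8aR)-2-[(acetyloxy)methyl]-5,5,8a-trimethyl-8-oxo-1,4,4a,5,6,7,8,8a-octahydronaphthalen-1-yl]-3-methylpentanoate
Product: 24 methyl (3R)-5-[(1S,4aR,8aR)-2-[(acetyloxy)methyl]-5,5,8a-trimethyl-8-[2-(4-methylbenzenesulfonyl)hydrazinylidene]-1,4,4a,5,6,7,8,8a-octahydronaphthalen-1-yl]-3-methylpentanoate
Conditions: TsNHNH2 (1.5 equiv), PPTS (10 mol%), 4 Å molecular sieves, THF, 65 °C
Reagents that add atoms: 4-methylbenzenesulfonohydrazide, Cc1ccc(cc1)S(=O)(=O)NN
Why: Acid-catalysed condensation of the C1 ketone with tosylhydrazide; the neopentyl carbonyl is slow, hence heat and water removal, and the ester, acetate and alkene are inert (the descriptor at C1 of the ring changes only through substituent priorities).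

Step 14
Reactants: 24 methyl (3R)-5-[(1S,4aR,8aR)-2-[(acetyloxy)methyl]-5,5,8a-trimethyl-8-[2-(4-methylbenzenesulfonyl)hydrazinylidene]-1,4,4a,5,6,7,8,8a-octahydronaphthalen-1-yl]-3-methylpentanoate
Product: 25 methyl (3R)-5-[(1S,4aR,8aR)-2-[(acetyloxy)methyl]-5,5,8a-trimethyl-1,4,4a,5,6,7,8,8a-octahydronaphthalen-1-yl]-3-methylpentanoate (CNP0149025.1)
Conditions: catecholborane (3 equiv), CHCl3, 0 °C to rt; then NaOAc·3H2O, 60 °C
Reagents that add atoms: none
Why: Catecholborane reduction of a tosylhydrazone: hydride adds to C=N, acetate then triggers loss of sulfinate to a diazene that expels N2 and leaves CH2 at C1. The ketone was not conjugated, so no alkene shift is possible, and the esters and the trisubstituted alkene are not attacked by catecholborane at these temperatures.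

**Compound list**

1 | 4,4-dimethylcyclohexane-1,3-dione | CC1(C)CCC(=O)CC1=O | starting material
2 | 3-ethoxy-6,6-dimethylcyclohex-2-en-1-one | CCOC1=CC(=O)C(C)(C)CC1 | intermediate
3 | allylmagnesium bromide | C=CC[Mg]Br | starting material
4 | 3-ethoxy-6,6-dimethyl-1-(prop-2-en-1-yl)cyclohex-2-en-1-ol (racemic, formed as its magnesium alkoxide) | CCOC1=CC(O)(CC=C)C(C)(C)CC1 | intermediate
5 | 4,4-dimethyl-3-(prop-2-en-1-yl)cyclohex-2-en-1-one | C=CCC1=CC(=O)CCC1(C)C | intermediate
6 | {[(3S)-4,4-dimethyl-3-(prop-2-en-1-yl)cyclohex-1-en-1-yl]oxy}diphenylsilane | C=CC[C@H]1C=C(O[SiH](c2ccccc2)c2ccccc2)CCC1(C)C | intermediate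
7 | (2S,3S)-2,4,4-trimethyl-3-(prop-2-en-1-yl)cyclohexan-1-one (2,3-trans) | O=C1CCC(C)(C)[C@@H](CC=C)[C@@H]1C | intermediate
8 | (2S,3S)-1,1-dimethoxy-2,4,4-trimethyl-3-(prop-2-en-1-yl)cyclohexane | COC1(OC)CCC(C)(C)[C@@H](CC=C)[C@@H]1C | intermediate
9 | methyl (3R)-3,7-dimethyloct-6-enoate (methyl (R)-citronellate) | COC(=O)C[C@H](C)CCC=C(C)C | starting material
10 | methyl (3R)-3-methyl-6-oxohexanoate | COC(=O)C[C@H](C)CCC=O | intermediate
11 | methyl (3R)-6-hydroxy-3-methylhexanoate | COC(=O)C[C@H](C)CCCO | intermediate
12 | methyl (3R)-6-iodo-3-methylhexanoate | COC(=O)C[C@H](C)CCCI | intermediate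
13 | [(4R)-6-methoxy-4-methyl-6-oxohexyl]triphenylphosphonium iodide | COC(=O)C[C@H](C)CCC[P+](c1ccccc1)(c1ccccc1)c1ccccc1.[I-] | intermediate
14 | 1-[(tert-butyldimethylsilyl)oxy]propan-2-one | CC(=O)CO[Si](C)(C)C(C)(C)C | starting material
15 | methyl (3R)-3-methyl-6-(triphenyl-λ5-phosphanylidene)hexanoate (ylide) | COC(=O)C[C@H](C)CCC=P(c1ccccc1)(c1ccccc1)c1ccccc1 | intermediate
16 | methyl (3R,6Z)-8-[(tert-butyldimethylsilyl)oxy]-3,7-dimethyloct-6-enoate | COC(=O)C[C@H](C)CC/C=C(/C)CO[Si](C)(C)C(C)(C)C | intermediate
17 | methyl (3R,6Z)-8-hydroxy-3,7-dimethyloct-6-enoate | COC(=O)C[C@H](C)CC/C=C(/C)CO | intermediate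
18 | methyl (3R,6Z)-8-{[(2S,3S)-1-methoxy-2,4,4-trimethyl-3-(prop-2-en-1-yl)cyclohexyl]oxy}-3,7-dimethyloct-6-enoate (mixed ketal, ketal carbon unassigned) | COC1(OC/C(C)=C\CC[C@@H](C)CC(=O)OC)CCC(C)(C)[C@@H](CC=C)[C@@H]1C | intermediate
19 | methyl (3R,6Z)-3,7-dimethyl-8-{[(3R)-2,4,4-trimethyl-3-(prop-2-en-1-yl)cyclohex-1-en-1-yl]oxy}oct-6-enoate (allyl enol ether) | C=CC[C@H]1C(C)=C(OC/C(C)=C\CC[C@@H](C)CC(=O)OC)CCC1(C)C | intermediate
20 | methyl (3R,6R)-3,7-dimethyl-6-[(1S,6R)-1,5,5-trimethyl-2-oxo-6-(prop-2-en-1-yl)cyclohexyl]oct-7-enoate | COC(=O)C[C@H](C)CC[C@H](C(C)=C)[C@]1(C)C(=O)CCC(C)(C)[C@H]1CC=C | intermediate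
21 | methyl (3R,6R)-7-(hydroxymethyl)-3-methyl-6-[(1R,6R)-1,5,5-trimethyl-2-oxo-6-(prop-2-en-1-yl)cyclohexyl]oct-7-enoate | COC(=O)C[C@H](C)CC[C@H](C(=C)CO)[C@]1(C)C(=O)CCC(C)(C)[C@H]1CC=C | intermediate
22 | methyl (3R,6R)-7-[(acetyloxy)methyl]-3-methyl-6-[(1R,6R)-1,5,5-trimethyl-2-oxo-6-(prop-2-en-1-yl)cyclohexyl]oct-7-enoate (metathesis precursor) | COC(=O)C[C@H](C)CC[C@H](C(=C)COC(C)=O)[C@]1(C)C(=O)CCC(C)(C)[C@H]1CC=C | intermediate
23 | methyl (3R)-5-[(1R,4aR,8aR)-2-[(acetyloxy)methyl]-5,5,8a-trimethyl-8-oxo-1,4,4a,5,6,7,8,8a-octahydronaphthalen-1-yl]-3-methylpentanoate (1-oxo derivative of the target) | COC(=O)C[C@H](C)CC[C@@H]1C(COC(C)=O)=CC[C@@H]2C(C)(C)CCC(=O)[C@@]12C | intermediate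
24 | methyl (3R)-5-[(1S,4aR,8aR)-2-[(acetyloxy)methyl]-5,5,8a-trimethyl-8-[2-(4-methylbenzenesulfonyl)hydrazinylidene]-1,4,4a,5,6,7,8,8a-octahydronaphthalen-1-yl]-3-methylpentanoate | COC(=O)C[C@H](C)CC[C@@H]1C(COC(C)=O)=CC[C@@H]2C(C)(C)CCC(=NNS(=O)(=O)c3ccc(C)cc3)[C@@]12C | intermediate
25 | methyl (3R)-5-[(1S,4aR,8aR)-2-[(acetyloxy)methyl]-5,5,8a-trimethyl-1,4,4a,5,6,7,8,8a-octahydronaphthalen-1-yl]-3-methylpentanoate | COC(=O)C[C@H](C)CC[C@@H]1C(COC(C)=O)=CC[C@@H]2C(C)(C)CCC[C@@]12C | target

**Step count**

Total: 14 steps. Longest linear sequence: 10 steps (steps 1–4 then 9–14, or steps 5–8 then 9–14).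

**Steps most likely to fail**

1. Step 9 (ketal Claisen). The oxocarbenium ion from the mixed ketal may lose its proton toward C2 as readily as toward C10, so that the [3,3] shift alkylates C2 instead of C10. Part of the material may also pass through a boat, which would erode the C9 configuration.
   Fallback, setting out from enone 5 and returning at 20: the enol ether is made by C–O cross-coupling instead of ketal exchange, so the double bond is locked at C1=C10. Enone 5 is reduced as in step 3, but silyl enol ether 6 is opened with Bu4N[Ph3SiF2] in the presence of dimethyl(methylidene)ammonium iodide to give the Mannich base F1. MeI and then NaHCO3 eliminate trimethylamine and give the α-methylene ketone F2. LiBH(s-Bu)3 at −78 °C adds hydride to the exocyclic carbon, and PhNTf2 traps the resulting C1=C10 enolate as the enol triflate F3. Ni(OAc)2·4H2O, cycloocta-1,5-diene and NaI exchange triflate for iodide to give the alkenyl iodide F4. CuI, 3,4,7,8-tetramethyl-1,10-phenanthroline and Cs2CO3 in toluene at 80 °C couple F4 with alcohol 17 to give enol ether 19 as one regioisomer, which is heated on to 20.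

2. Step 10 (allylic oxidation). The new allylic alcohol may be over-oxidised to the enal, or the ene reaction may stray to the allyl arm or to C9–H.
   Fallback, setting out from 20 and returning at 22: ene-type chlorination with hypochlorous acid, generated from Ca(OCl)2 and CO2 in CH2Cl2/water at 0 °C, should give the allylic chloride F5. CsOAc in DMF at 50 °C then displaces chloride and gives acetate 22 directly, with no alcohol stage to over-oxidise.

3. Step 14 (hydrazone reduction). Hydride transfer to the neopentyl C=N may be too slow, so that the hydrazone survives or breaks down on heating with acetate through diazo and carbene pathways to ring A alkenes.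
   Fallback, setting out from 23 and returning at 25: NaBH4 in MeOH at 0 °C reduces the C1 ketone to the secondary alcohol F6 (either epimer serves). 1,1′-Thiocarbonyldiimidazole and DMAP in 1,2-dichloroethane at reflux give the imidazole-1-carbothioate F7. Bu3SnH and AIBN in toluene at 100 °C then remove the C–O bond by Barton–McCombie radical deoxygenation and give 25.

**Further compounds**

F1 | step 9 | (3S)-2-[(dimethylamino)methyl]-4,4-dimethyl-3-(prop-2-en-1-yl)cyclohexan-1-one (Mannich base, C2 unassigned) | CN(C)CC1C(=O)CCC(C)(C)[C@H]1CC=C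
F2 | step 9 | (3R)-4,4-dimethyl-2-methylidene-3-(prop-2-en-1-yl)cyclohexan-1-one | C=C1C(=O)CCC(C)(C)[C@H]1CC=C
F3 | step 9 | (3R)-2,4,4-trimethyl-3-(prop-2-en-1-yl)cyclohex-1-en-1-yl trifluoromethanesulfonate | C=CC[C@H]1C(C)=C(OS(=O)(=O)C(F)(F)F)CCC1(C)C
F4 | step 9 | (3R)-1-iodo-2,4,4-trimethyl-3-(prop-2-en-1-yl)cyclohex-1-ene | C=CC[C@H]1C(C)=C(I)CCC1(C)C
F5 | step 10 | 17-chloro analogue of 22 (chloromethyl in place of acetoxymethyl on C8; same configuration at C5, C9, C10, C13) | COC(=O)C[C@H](C)CC[C@H](C(=C)CCl)[C@]1(C)C(=O)CCC(C)(C)[C@H]1CC=C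
F6 | step 14 | 1-hydroxy analogue of 25 (secondary alcohol at C1, either epimer) | COC(=O)C[C@H](C)CC[C@@H]1C(COC(C)=O)=CC[C@@H]2C(C)(C)CCC(O)[C@@]12C
F7 | step 14 | O-(imidazol-1-ylthiocarbonyl) derivative of F6 | COC(=O)C[C@H](C)CC[C@@H]1C(COC(C)=O)=CC[C@@H]2C(C)(C)CCC(OC(=S)n3ccnc3)[C@@]12C
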